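**Retrosynthetic overview**

1. Late stage: the C5 ester comes from opening 3-methylglutaconic anhydride with the C5 hydroxyl of a cis-5,6-diol. The C1 acyl chain comes from a C1 vinyl group (Wacker oxidation, then formaldehyde aldol), the cis-diol from a C5=C6 enol acetate (epoxidation, then C6 ketone reduction), and the C8 methyl from a C8 formyl group.
2. Key disconnection: a retro-[4+2] across C7–C8 and C4a–C8a opens both rings at once to an acyclic trienal, in which the (E)-enal C8a=C8–CHO is tethered through C1–C2–C3=C4 to the 2-acetoxydiene C4a=C5–C6(OAc)=C7.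
3. Enabling feature: ring B carries the C6 oxygen next to the unsubstituted C7H2, and the C8 methyl next to the ring-fusion carbon C8a. C6/C7 can therefore be the enol end of a diene and C8a=C8 an enal (methyl carried as CHO), while the cis C3=C4 alkene of ring A is a rigid four-atom tether.
4. Acyclic precursor: C1 (quaternary) and C2 are set by Ireland–Claisen rearrangement of the (R)-3-methylpentanoate of a glyceraldehyde-derived dienyl carbinol (chirality transfer). The (Z,E)-dienone comes from Sonogashira coupling and Lindlar reduction.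
5. Ring order: rings A and B form together in step 15 (ring A through the tether by C4a–C8a, ring B closed by C7–C8); no ring of the target exists before that step.

Key step: step 15

Assumption: 1, 7, 15 and the L-fructose-derived epoxidation ketone of step 18 are taken as catalogue compounds; 7 brings in the sec-butyl stereocentre unchanged.
Locants: the decalin numbering of the target is used for ring and open-chain compounds alike (C1 quaternary carbon, C2 sec-butyl-bearing carbon, C3=C4, ring fusion C4a/C8a, C5 and C6 oxygenated, C8 methyl-bearing). β is the face of the C1 methyl group, H4a and both ring oxygens; α is the face of H8a, the sec-butyl group and the C8 methyl group.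

**Step 1**
Reactants: 1 (S)-2,2-dimethyl-1,3-dioxolane-4-carbaldehyde; 2 2-(triphenylphosphoranylidene)propanal
Product: 3 (R,E)-3-(2,2-dimethyl-1,3-dioxolan-4-yl)-2-methylprop-2-enal
Conditions: PhMe, 80 °C
Reagents that add atoms: none
Why: Wittig olefination with a stabilised formyl ylide is E-selective and leaves the α-alkoxy stereocentre untouched (its descriptor changes from S to R only because the substituent priorities change).

**Step 2**
Reactants: 3 (R,E)-3-(2,2-dimethyl-1,3-dioxolan-4-yl)-2-methylprop-2-enal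
Product: 4 (R)-2,2-dimethyl-4-[(1E)-2-methylbuta-1,3-dien-1-yl]-1,3-dioxolane
Conditions: Ph3PCH3Br, n-BuLi, THF, −78 → 0 °C
Reagents that add atoms: methyltriphenylphosphonium bromide, C[P+](c1ccccc1)(c1ccccc1)c1ccccc1.[Br-]
Why: Wittig methylenation of the non-enolisable enal should give the terminal diene with the trisubstituted E-alkene unchanged.

**Step 3**
Reactants: 4 (R)-2,2-dimethyl-4-[(1E)-2-methylbuta-1,3-dien-1-yl]-1,3-dioxolane
Product: 5 (2R,3E)-4-methylhexa-3,5-diene-1,2-diol
Conditions: AcOH/H2O (4:1), 23 °C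
Reagents that add atoms: none
Why: Mild acetal hydrolysis cleaves the acetonide at the ketal carbon, so the allylic C–O bond and the stereocentre are not affected.

**Step 4**
Reactants: 5 (2R,3E)-4-methylhexa-3,5-diene-1,2-diol
Product: 6 (2R,3E)-1-[(tert-butyldimethylsilyl)oxy]-4-methylhexa-3,5-dien-2-ol
Conditions: TBSCl (1.05 equiv), imidazole, CH2Cl2, −20 °C
Reagents that add atoms: tert-butyldimethylsilyl chloride, CC(C)(C)[Si](C)(C)Cl
Why: Silylation is selective for the primary hydroxyl on steric grounds and leaves the secondary dienyl carbinol free for esterification.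

**Step 5**
Reactants: 6 (2R,3E)-1-[(tert-butyldimethylsilyl)oxy]-4-methylhexa-3,5-dien-2-ol; 7 (R)-3-methylpentanoic acid
Product: 8 (2R,3E)-1-[(tert-butyldimethylsilyl)oxy]-4-methylhexa-3,5-dien-2-yl (3R)-3-methylpentanoate
Conditions: DCC, DMAP (cat.), CH2Cl2, 0 → 23 °C
Reagents that add atoms: none
Why: Steglich esterification joins the two chiral pieces under neutral conditions, without ionising the dienyl carbinol or touching either stereocentre.

**Step 6**
Reactants: 8 (2R,3E)-1-[(tert-butyldimethylsilyl)oxy]-4-methylhexa-3,5-dien-2-yl (3R)-3-methylpentanoate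
Product: 11 (2R,3R,4E)-2-[(2R)-butan-2-yl]-6-[(tert-butyldimethylsilyl)oxy]-3-ethenyl-3-methylhex-4-enoic acid, via silyl ketene acetal 9 (not isolated), via trimethylsilyl ester 10 (not isolated)
Conditions: LiN(i-Pr)2 (LDA), THF, −78 °C; TMSCl, Et3N; −78 → 60 °C; aq. citric acid
Reagents that add atoms: none
Why: Ireland–Claisen rearrangement: kinetic enolisation in THF should give the (E)-silyl ketene acetal, and the chair transition state with the CH2OTBS group of the carbinol carbon equatorial (sec-butyl and the alkene methyl axial) forms the C1–C2 bond, setting the quaternary C1 and C2 by chirality transfer from the carbinol carbon, which becomes the (E)-alkene C8a=C8.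

**Step 7**
Reactants: 11 (2R,3R,4E)-2-[(2R)-butan-2-yl]-6-[(tert-butyldimethylsilyl)oxy]-3-ethenyl-3-methylhex-4-enoic acid
Product: 12 (2R,3R,4E)-2-[(2R)-butan-2-yl]-6-[(tert-butyldimethylsilyl)oxy]-3-ethenyl-3-methylhex-4-en-1-ol
Conditions: LiAlH4, Et2O, 0 °C
Reagents that add atoms: none
Why: Hydride reduction of the acid gives the primary alcohol, while the silyl ether and the isolated alkenes are inert.

**Step 8**
Reactants: 12 (2R,3R,4E)-2-[(2R)-butan-2-yl]-6-[(tert-butyldimethylsilyl)oxy]-3-ethenyl-3-methylhex-4-en-1-ol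
Product: 13 (2R,3R,4E)-2-[(2R)-butan-2-yl]-6-[(tert-butyldimethylsilyl)oxy]-3-ethenyl-3-methylhex-4-enal
Conditions: Dess–Martin periodinane, CH2Cl2, 0 → 23 °C
Reagents that add atoms: none
Why: Dess–Martin oxidation stops at the aldehyde and should not epimerise the hindered C2 centre next to the quaternary C1.

**Step 9**
Reactants: 13 (2R,3R,4E)-2-[(2R)-butan-2-yl]-6-[(tert-butyldimethylsilyl)oxy]-3-ethenyl-3-methylhex-4-enal
Product: 14 (3S,4R,5E)-3-[(2R)-butan-2-yl]-7-[(tert-butyldimethylsilyl)oxy]-4-ethenyl-4-methylhept-5-en-1-yne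
Conditions: Ohira–Bestmann reagent, K2CO3, MeOH, 0 → 23 °C
Reagents that add atoms: dimethyl (1-diazo-2-oxopropyl)phosphonate, CC(=O)C(=[N+]=[N-])P(=O)(OC)OC
Why: Seyferth–Gilbert homologation with the Ohira–Bestmann reagent converts the aldehyde into the terminal alkyne (adding C4) under mild carbonate conditions that the hindered α-centre should survive.

**Step 10**
Reactants: 14 (3S,4R,5E)-3-[(2R)-butan-2-yl]-7-[(tert-butyldimethylsilyl)oxy]-4-ethenyl-4-methylhept-5-en-1-yne; 15 (E)-4-chlorobut-3-en-2-one
Product: 16 (3E,9E)-7-[(2R)-butan-2-yl]-11-[(tert-butyldimethylsilyl)oxy]-8-ethenyl-8-methylundeca-3,9-dien-5-yn-2-one [C7/C8 as C3/C4 of 14]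
Conditions: PdCl2(PPh3)2 (3 mol %), CuI (6 mol %), Et3N, THF, 0 → 23 °C
Reagents that add atoms: none
Why: Sonogashira coupling of the terminal alkyne with the activated β-chlorovinyl ketone retains the (E)-geometry and installs C4a–C7 in one step, and because the organopalladium species sits on the enone partner it cannot cyclise onto the alkenes of 14.

**Step 11**
Reactants: 16 (3E,9E)-7-[(2R)-butan-2-yl]-11-[(tert-butyldimethylsilyl)oxy]-8-ethenyl-8-methylundeca-3,9-dien-5-yn-2-one
Product: 17 (3E,5Z,9E)-7-[(2R)-butan-2-yl]-11-[(tert-butyldimethylsilyl)oxy]-8-ethenyl-8-methylundeca-3,5,9-trien-2-one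
Conditions: H2 (1 atm), Pd/CaCO3 poisoned with Pb(OAc)2 (Lindlar catalyst), quinoline, EtOAc, 0 °C, stopped after one equivalent of H2
Reagents that add atoms: none
Why: Lindlar semi-hydrogenation adds hydrogen syn to the alkyne and so creates the cis C3=C4 alkene of ring A, while the hindered vinyl group and the other alkenes react much more slowly on the poisoned catalyst.

**Step 12**
Reactants: 17 (3E,5Z,9E)-7-[(2R)-butan-2-yl]-11-[(tert-butyldimethylsilyl)oxy]-8-ethenyl-8-methylundeca-3,5,9-trien-2-one
Product: 18 (3E,5Z,9E)-7-[(2R)-butan-2-yl]-11-[(tert-butyldimethylsilyl)oxy]-8-ethenyl-8-methylundeca-1,3,5,9-tetraen-2-yl acetate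
Conditions: KN(SiMe3)2, THF, −78 °C; then Ac2O, −78 → −40 °C
Reagents that add atoms: acetic anhydride, CC(=O)OC(C)=O
Why: Kinetic deprotonation of the methyl ketone at CH3 and O-acetylation of the potassium enolate (enolate trapping) should give the cross-conjugated, acid-stable 2-acetoxydiene C4a=C5–C6(OAc)=C7.

**Step 13**
Reactants: 18 (3E,5Z,9E)-7-[(2R)-butan-2-yl]-11-[(tert-butyldimethylsilyl)oxy]-8-ethenyl-8-methylundeca-1,3,5,9-tetraen-2-yl acetate
Product: 19 (3E,5Z,9E)-7-[(2R)-butan-2-yl]-8-ethenyl-11-hydroxy-8-methylundeca-1,3,5,9-tetraen-2-yl acetate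
Conditions: HF·pyridine, THF/pyridine, 0 °C
Reagents that add atoms: none
Why: Fluoride-mediated desilylation removes the primary allylic silyl ether, and the enol acetate and the triene are stable to buffered HF·pyridine.

**Step 14**
Reactants: 19 (3E,5Z,9E)-7-[(2R)-butan-2-yl]-8-ethenyl-11-hydroxy-8-methylundeca-1,3,5,9-tetraen-2-yl acetate
Product: 20 (3E,5Z,9E)-7-[(2R)-butan-2-yl]-8-ethenyl-8-methyl-11-oxoundeca-1,3,5,9-tetraen-2-yl acetate
Conditions: MnO2 (activated, excess), CH2Cl2, 23 °C, dark
Reagents that add atoms: none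
Why: MnO2 oxidises only the allylic alcohol and should give the (E)-enal without isomerising the (Z,E)-triene or touching the enol acetate.

**Step 15**
Reactants: 20 (3E,5Z,9E)-7-[(2R)-butan-2-yl]-8-ethenyl-8-methyl-11-oxoundeca-1,3,5,9-tetraen-2-yl acetate
Product: 21 6-acetoxy-2α-[(R)-sec-butyl]-1α-ethenyl-8α-formyl-1β-methyl-1,2,4aβ,7,8,8aα-hexahydronaphthalene
Conditions: (2R,5R)-5-benzyl-2-tert-butyl-3-methylimidazolidin-4-one·TfOH (20 mol %), MeCN/H2O (98:2), −20 → 5 °C
Reagents that add atoms: none
Why: The secondary amine condenses with the enal to an (E)-iminium ion (LUMO lowering), the tethered 2-acetoxydiene adds to it in an asynchronous endo [4+2] in which C4a–C8a forms ahead of C7–C8, and hydrolysis of the product iminium ion releases 21 and the catalyst. The closest known reaction type is the imidazolidinone-catalysed enantioselective intramolecular Diels–Alder reaction of trienals to trans-fused bicyclo[4.4.0]decene aldehydes. Ring A closes through the four-atom tether C1–C2–C3=C4 (six-membered, bond C4a–C8a), and ring B is the new cyclohexene, closed by the bond C7–C8 between the terminal diene carbon and the α-carbon of the enal. C8 and C8a are trans because the (E)-enal adds suprafacially, the ring fusion is trans because the iminium group lies endo over the diene, and the absolute sense at C4a, C8a and C8 follows from the benzyl group of the (2R,5R)-catalyst, which covers one face of the iminium ion so that the diene reaches C8a from the face that gives 8aα-H; C1 and C2 were fixed in step 6 and their own facial bias is expected to be small. The step needs chemoselection between the two alkenyl arms on C1 (only the iminium arm is activated, the vinyl group stays), regiocontrol (fixed by the tether length), endo over exo selectivity (favoured under iminium catalysis) and π-facial control (catalyst), and the cis C3=C4 and (E)-C4a=C5 geometry excludes 6π-electrocyclisation of the triene.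

**Step 16**
Reactants: 21 6-acetoxy-2α-[(R)-sec-butyl]-1α-ethenyl-8α-formyl-1β-methyl-1,2,4aβ,7,8,8aα-hexahydronaphthalene
Product: 22 (E)-p-toluenesulfonylhydrazone of 21
Conditions: TsNHNH2, THF, 4 Å MS, 23 °C
Reagents that add atoms: p-toluenesulfonyl hydrazide, Cc1ccc(cc1)S(=O)(=O)NN
Why: Condensation of the aldehyde with tosylhydrazide gives the tosylhydrazone under neutral conditions, and C8 already holds the equatorial, more stable configuration.

**Step 17**
Reactants: 22 (E)-p-toluenesulfonylhydrazone of 21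
Product: 23 6-acetoxy-2α-[(R)-sec-butyl]-1α-ethenyl-1β,8α-dimethyl-1,2,4aβ,7,8,8aα-hexahydronaphthalene
Conditions: catecholborane, CHCl3, 0 °C; then NaOAc·3H2O, 60 °C
Reagents that add atoms: none
Why: Catecholborane reduction of the tosylhydrazone and acetate-induced loss of sulfinate and N2 from the diazene (reductive deoxygenation of an aldehyde through its tosylhydrazone) turn the formyl group into the C8 methyl group without touching the alkenes or the enol acetate.

**Step 18**
Reactants: 23 6-acetoxy-2α-[(R)-sec-butyl]-1α-ethenyl-1β,8α-dimethyl-1,2,4aβ,7,8,8aα-hexahydronaphthalene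
Product: 24 6α-acetoxy-5β,6β-epoxide of 23
Conditions: 1,2:4,5-di-O-isopropylidene-β-L-erythro-2,3-hexodiulo-2,6-pyranose (L-fructose-derived Shi ketone, 30 mol %), Oxone (2KHSO5·KHSO4·K2SO4), K2CO3, Bu4NHSO4, MeCN/dimethoxymethane–aq. Na2B4O7 buffer, 0 °C
Reagents that add atoms: potassium peroxymonosulfate, [K+].[O-]S(=O)(=O)OO
Why: Shi asymmetric epoxidation (dioxirane from the chiral ketone) is selective for the electron-rich trisubstituted enol acetate over the cis-disubstituted and monosubstituted alkenes, and by the spiro transition-state model for 1-substituted cyclohexenes the L-fructose-derived ketone should deliver oxygen to the β face, which sets C5.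

**Step 19**
Reactants: 24 6α-acetoxy-5β,6β-epoxide of 23
Product: 26 2α-[(R)-sec-butyl]-1α-ethenyl-1β,8α-dimethyl-1,2,4aβ,5,6,7,8,8aα-octahydronaphthalene-5β,6β-diol, via lithium alkoxide of the hydroxy ketone 25 (not isolated)
Conditions: LiBH(s-Bu)3 (L-Selectride, 4 equiv), THF, −78 → 0 °C; then H2O
Reagents that add atoms: none
Why: Hydride first cleaves the acetate, the epoxy alkoxide collapses to the 5β-oxido 6-ketone 25 with the C5–O bond retained, and the bulky borohydride then attacks the cyclohexanone along the equatorial direction on the α face to give the axial 6β-alcohol and thus the cis-diol (stereoselective ketone reduction).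

**Step 20**
Reactants: 26 2α-[(R)-sec-butyl]-1α-ethenyl-1β,8α-dimethyl-1,2,4aβ,5,6,7,8,8aα-octahydronaphthalene-5β,6β-diol
Product: 27 1α-acetyl-2α-[(R)-sec-butyl]-1β,8α-dimethyl-1,2,4aβ,5,6,7,8,8aα-octahydronaphthalene-5β,6β-diol
Conditions: PdCl2 (10 mol %), CuCl, O2 (1 atm), DMF/H2O (7:1), 23 °C
Reagents that add atoms: water, O
Why: Tsuji–Wacker oxidation converts the terminal vinyl group with Markovnikov selectivity into the methyl ketone, while the internal cis C3=C4 alkene reacts far more slowly and free hydroxyls are tolerated.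

**Step 21**
Reactants: 27 1α-acetyl-2α-[(R)-sec-butyl]-1β,8α-dimethyl-1,2,4aβ,5,6,7,8,8aα-octahydronaphthalene-5β,6β-diol
Product: 29 1-{2α-[(R)-sec-butyl]-5β,6β-dihydroxy-1β,8α-dimethyl-1,2,4aβ,5,6,7,8,8aα-octahydronaphthalen-1α-yl}-3-hydroxypropan-1-one, via tris(trimethylsilyl) derivative 28 (not isolated)
Conditions: TMSOTf, Et3N, CH2Cl2, 0 °C; solvent exchange; aq. HCHO (37 %), Yb(OTf)3 (10 mol %), THF, 23 °C; then 0.5 M HCl, 0 °C
Reagents that add atoms: formaldehyde, C=O
Why: Soft enolisation can only occur toward the CH3 group because C1 is quaternary, and the lanthanide-triflate-catalysed aqueous Mukaiyama aldol reaction of the silyl enol ether with formaldehyde adds the hydroxymethyl carbon, the transient silyl ethers being hydrolysed on acidic work-up.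

**Step 22**
Reactants: 29 1-{2α-[(R)-sec-butyl]-5β,6β-dihydroxy-1β,8α-dimethyl-1,2,4aβ,5,6,7,8,8aα-octahydronaphthalen-1α-yl}-3-hydroxypropan-1-one
Product: 30 3-O-tert-butyldimethylsilyl ether of 29
Conditions: TBSCl (1.1 equiv), imidazole, CH2Cl2, −10 °C
Reagents that add atoms: tert-butyldimethylsilyl chloride, CC(C)(C)[Si](C)(C)Cl
Why: Silylation should take the primary hydroxyl selectively over the two ring hydroxyls, so that only these two remain free for the acylation.

**Step 23**
Reactants: 31 3-methylglutaconic acid (3-methylpent-2-enedioic acid, commercial E/Z mixture)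
Product: 32 3-methylglutaconic anhydride (4-methyl-2H-pyran-2,6(3H)-dione)
Conditions: Ac2O, 80 °C; removal of volatiles
Reagents that add atoms: none
Why: Dehydration with acetic anhydride closes the six-membered cyclic anhydride, which can only hold the cis (Z) arrangement of the two carboxyl carbons (the E acid isomerises through its mixed anhydride).

**Step 24**
Reactants: 30 3-O-tert-butyldimethylsilyl ether of 29; 32 3-methylglutaconic anhydride
Product: 33 O-tert-butyldimethylsilyl tandyukisin C (C5 ester, free acid)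
Conditions: 32 (1.5 equiv), PhMe, 50 °C, no base
Reagents that add atoms: none
Why: Alcoholysis of the cyclic anhydride: the equatorial C5 hydroxyl is more accessible than the axial C6 hydroxyl and attacks the non-conjugated, more electrophilic carbonyl, so the cis double bond of the ring stays conjugated with the liberated acid and the (Z)-half ester of the target results.

**Step 25**
Reactants: 33 O-tert-butyldimethylsilyl tandyukisin C
Product: 34 tandyukisin C
Conditions: HF·pyridine, THF/pyridine, 0 → 23 °C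
Reagents that add atoms: none
Why: Buffered HF·pyridine cleaves the primary silyl ether without β-elimination of the β-hydroxy ketone, acyl migration or isomerisation of the glutaconate.

**Compound list**

1 | (S)-2,2-dimethyl-1,3-dioxolane-4-carbaldehyde | CC1(C)OC[C@@H](C=O)O1 | starting material
2 | 2-(triphenylphosphoranylidene)propanal | CC(C=O)=P(c1ccccc1)(c1ccccc1)c1ccccc1 | starting material
3 | (R,E)-3-(2,2-dimethyl-1,3-dioxolan-4-yl)-2-methylprop-2-enal | CC1(C)OC[C@@H](/C=C(\C)C=O)O1 | intermediate
4 | (R)-2,2-dimethyl-4-[(1E)-2-methylbuta-1,3-dien-1-yl]-1,3-dioxolane | CC1(C)OC[C@@H](/C=C(\C)C=C)O1 | intermediate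
5 | (2R,3E)-4-methylhexa-3,5-diene-1,2-diol | OC[C@H](O)/C=C(\C)C=C | intermediate
6 | (2R,3E)-1-[(tert-butyldimethylsilyl)oxy]-4-methylhexa-3,5-dien-2-ol | CC(C)(C)[Si](C)(C)OC[C@H](O)/C=C(\C)C=C | intermediate
7 | (R)-3-methylpentanoic acid | CC[C@@H](C)CC(=O)O | starting material
8 | (2R,3E)-1-[(tert-butyldimethylsilyl)oxy]-4-methylhexa-3,5-dien-2-yl (3R)-3-methylpentanoate | CC[C@@H](C)CC(=O)O[C@@H](CO[Si](C)(C)C(C)(C)C)/C=C(\C)C=C | intermediate
9 | (E)-trimethylsilyl ketene acetal of 8, sec-butyl cis to the allylic oxygen (not isolated) | CC[C@@H](C)/C=C(/O[Si](C)(C)C)O[C@@H](CO[Si](C)(C)C(C)(C)C)/C=C(\C)C=C | intermediate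
10 | trimethylsilyl ester of 11 (not isolated) | CC[C@@H](C)[C@@H](C(=O)O[Si](C)(C)C)[C@](C)(C=C)/C=C/CO[Si](C)(C)C(C)(C)C | intermediate
11 | (2R,3R,4E)-2-[(2R)-butan-2-yl]-6-[(tert-butyldimethylsilyl)oxy]-3-ethenyl-3-methylhex-4-enoic acid | CC[C@@H](C)[C@@H](C(=O)O)[C@](C)(C=C)/C=C/CO[Si](C)(C)C(C)(C)C | intermediate
12 | (2R,3R,4E)-2-[(2R)-butan-2-yl]-6-[(tert-butyldimethylsilyl)oxy]-3-ethenyl-3-methylhex-4-en-1-ol | CC[C@@H](C)[C@@H](CO)[C@](C)(C=C)/C=C/CO[Si](C)(C)C(C)(C)C | intermediate
13 | (2R,3R,4E)-2-[(2R)-butan-2-yl]-6-[(tert-butyldimethylsilyl)oxy]-3-ethenyl-3-methylhex-4-enal | CC[C@@H](C)[C@@H](C=O)[C@](C)(C=C)/C=C/CO[Si](C)(C)C(C)(C)C | intermediate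
14 | (3S,4R,5E)-3-[(2R)-butan-2-yl]-7-[(tert-butyldimethylsilyl)oxy]-4-ethenyl-4-methylhept-5-en-1-yne | CC[C@@H](C)[C@@H](C#C)[C@](C)(C=C)/C=C/CO[Si](C)(C)C(C)(C)C | intermediate
15 | (E)-4-chlorobut-3-en-2-one | CC(=O)/C=C/Cl | starting material
16 | (3E,9E)-7-[(2R)-butan-2-yl]-11-[(tert-butyldimethylsilyl)oxy]-8-ethenyl-8-methylundeca-3,9-dien-5-yn-2-one [C7/C8 as C3/C4 of 14] | CC[C@@H](C)[C@@H](C#C/C=C/C(C)=O)[C@](C)(C=C)/C=C/CO[Si](C)(C)C(C)(C)C | intermediate
17 | (3E,5Z,9E)-7-[(2R)-butan-2-yl]-11-[(tert-butyldimethylsilyl)oxy]-8-ethenyl-8-methylundeca-3,5,9-trien-2-one | CC[C@@H](C)[C@@H](/C=C\C=C\C(C)=O)[C@](C)(C=C)/C=C/CO[Si](C)(C)C(C)(C)C | intermediate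
18 | (3E,5Z,9E)-7-[(2R)-butan-2-yl]-11-[(tert-butyldimethylsilyl)oxy]-8-ethenyl-8-methylundeca-1,3,5,9-tetraen-2-yl acetate | CC[C@@H](C)[C@@H](/C=C\C=C\C(=C)OC(C)=O)[C@](C)(C=C)/C=C/CO[Si](C)(C)C(C)(C)C | intermediate
19 | (3E,5Z,9E)-7-[(2R)-butan-2-yl]-8-ethenyl-11-hydroxy-8-methylundeca-1,3,5,9-tetraen-2-yl acetate | CC[C@@H](C)[C@@H](/C=C\C=C\C(=C)OC(C)=O)[C@](C)(C=C)/C=C/CO | intermediate
20 | (3E,5Z,9E)-7-[(2R)-butan-2-yl]-8-ethenyl-8-methyl-11-oxoundeca-1,3,5,9-tetraen-2-yl acetate | CC[C@@H](C)[C@@H](/C=C\C=C\C(=C)OC(C)=O)[C@](C)(C=C)/C=C/C=O | intermediate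
21 | 6-acetoxy-2α-[(R)-sec-butyl]-1α-ethenyl-8α-formyl-1β-methyl-1,2,4aβ,7,8,8aα-hexahydronaphthalene (trans-fused) | CC[C@@H](C)[C@H]1C=C[C@H]2C=C(OC(C)=O)C[C@@H](C=O)[C@@H]2[C@@]1(C)C=C | intermediate
22 | (E)-p-toluenesulfonylhydrazone of 21 | CC[C@@H](C)[C@H]1C=C[C@H]2C=C(OC(C)=O)C[C@@H](/C=N/NS(=O)(=O)c3ccc(C)cc3)[C@@H]2[C@@]1(C)C=C | intermediate
23 | 6-acetoxy-2α-[(R)-sec-butyl]-1α-ethenyl-1β,8α-dimethyl-1,2,4aβ,7,8,8aα-hexahydronaphthalene | CC[C@@H](C)[C@H]1C=C[C@H]2C=C(OC(C)=O)C[C@@H](C)[C@@H]2[C@@]1(C)C=C | intermediate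
24 | 6α-acetoxy-5β,6β-epoxide of 23 | CC[C@@H](C)[C@H]1C=C[C@H]2[C@@H]3O[C@]3(OC(C)=O)C[C@@H](C)[C@@H]2[C@@]1(C)C=C | intermediate
25 | lithium 5β-alkoxide of the 5β-hydroxy-6-ketone (not isolated) | CC[C@@H](C)[C@H]1C=C[C@H]2[C@H]([O-])C(=O)C[C@@H](C)[C@@H]2[C@@]1(C)C=C.[Li+] | intermediate
26 | 2α-[(R)-sec-butyl]-1α-ethenyl-1β,8α-dimethyl-1,2,4aβ,5,6,7,8,8aα-octahydronaphthalene-5β,6β-diol | CC[C@@H](C)[C@H]1C=C[C@H]2[C@H](O)[C@H](O)C[C@@H](C)[C@@H]2[C@@]1(C)C=C | intermediate
27 | 1α-acetyl-2α-[(R)-sec-butyl]-1β,8α-dimethyl-1,2,4aβ,5,6,7,8,8aα-octahydronaphthalene-5β,6β-diol | CC[C@@H](C)[C@H]1C=C[C@H]2[C@H](O)[C@H](O)C[C@@H](C)[C@@H]2[C@@]1(C)C(C)=O | intermediate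
28 | 5,6-bis-O-trimethylsilyl ether and trimethylsilyl enol ether of 27 (not isolated) | CC[C@@H](C)[C@H]1C=C[C@H]2[C@H](O[Si](C)(C)C)[C@H](O[Si](C)(C)C)C[C@@H](C)[C@@H]2[C@@]1(C)C(=C)O[Si](C)(C)C | intermediate
29 | 1-{2α-[(R)-sec-butyl]-5β,6β-dihydroxy-1β,8α-dimethyl-1,2,4aβ,5,6,7,8,8aα-octahydronaphthalen-1α-yl}-3-hydroxypropan-1-one | CC[C@@H](C)[C@H]1C=C[C@H]2[C@H](O)[C@H](O)C[C@@H](C)[C@@H]2[C@@]1(C)C(=O)CCO | intermediate
30 | 3-O-tert-butyldimethylsilyl ether of 29 | CC[C@@H](C)[C@H]1C=C[C@H]2[C@H](O)[C@H](O)C[C@@H](C)[C@@H]2[C@@]1(C)C(=O)CCO[Si](C)(C)C(C)(C)C | intermediate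
31 | 3-methylglutaconic acid (E/Z mixture) | CC(CC(=O)O)=CC(=O)O | starting material
32 | 3-methylglutaconic anhydride | CC1=CC(=O)OC(=O)C1 | intermediate
33 | O-tert-butyldimethylsilyl tandyukisin C | CC[C@@H](C)[C@H]1C=C[C@H]2[C@H](OC(=O)C/C(C)=C\C(=O)O)[C@H](O)C[C@@H](C)[C@@H]2[C@@]1(C)C(=O)CCO[Si](C)(C)C(C)(C)C | intermediate
34 | tandyukisin C | CC[C@@H](C)[C@H]1C=C[C@H]2[C@H](OC(=O)C/C(C)=C\C(=O)O)[C@H](O)C[C@@H](C)[C@@H]2[C@@]1(C)C(=O)CCO | target

**Step count and risks**

Total step count: 25. Longest linear sequence: 24 steps (steps 1–22, 24 and 25; step 23 prepares 32 on a side branch).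

Steps most likely to fail:

1. Step 15 (key cycloaddition). Iminium formation and cycloaddition may be slow at an enal whose β-carbon is attached to a quaternary centre. The dienyl acetate may be lost during a long reaction (hydrolysis, acetyl transfer to the amine). A mismatch between the catalyst and the existing C1/C2 centres may erode facial selectivity. Fallback: setting out from 20, the ring closure is run under chiral Lewis-acid catalysis instead of covalent amine catalysis, with a cationic oxazaborolidine (from diphenylprolinol and o-tolylboronic acid, activated with Tf2NH) in anhydrous CH2Cl2 at −78 °C. The enal is then activated more strongly, and neither water nor a nucleophilic amine is present. The catalyst antipode that delivers the diene to the same face of C8a is chosen. The product is again 21, where the route is rejoined; no new compound is made.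

2. Step 11 (semi-hydrogenation). Over-reduction of the new diene or of the vinyl group may occur, as may Z to E isomerisation of the conjugated dienone on the catalyst. Fallback: the cis alkene is built by olefination instead of reduction, setting out from aldehyde 13. Still–Gennari olefination (methyl bis(2,2,2-trifluoroethyl)phosphonoacetate, KN(SiMe3)2, 18-crown-6, THF, −78 °C) gives the methyl (Z)-enoate F1. Reduction with i-Bu2AlH gives the (Z)-allylic alcohol F2, and MnO2 gives the (Z)-enal F3. Wittig reaction of F3 with 1-(triphenylphosphoranylidene)propan-2-one (CH2Cl2, 23 °C, E-selective) gives 17, where the route is rejoined; compounds 14 and 16 are bypassed.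

3. Step 24 (acylation). Acylation may occur at the axial C6 hydroxyl, or the acyl group may migrate between the cis hydroxyls. Opening of the anhydride by a hindered secondary alcohol may be slow. If heat or base is needed, the glutaconate double bond may migrate or isomerise. Fallback: the two oxygens are differentiated through a temporary tin acetal, setting out from 30. Bu2SnO in PhMe at reflux with removal of water gives the dibutylstannylene acetal F4, in which the equatorial C5 oxygen is the activated one. F4 is then treated with 32 at 23 °C under neutral conditions, and hydrolytic work-up gives 33, where the route is rejoined.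

**Further compounds**

F0 | step 15 | none | none
F1 | step 11 | methyl (2Z,6E)-4-[(2R)-butan-2-yl]-8-[(tert-butyldimethylsilyl)oxy]-5-ethenyl-5-methylocta-2,6-dienoate [C4/C5 as C2/C3 of 13] | CC[C@@H](C)[C@@H](/C=C\C(=O)OC)[C@](C)(C=C)/C=C/CO[Si](C)(C)C(C)(C)C
F2 | step 11 | (2Z,6E)-4-[(2R)-butan-2-yl]-8-[(tert-butyldimethylsilyl)oxy]-5-ethenyl-5-methylocta-2,6-dien-1-ol | CC[C@@H](C)[C@@H](/C=C\CO)[C@](C)(C=C)/C=C/CO[Si](C)(C)C(C)(C)C
F3 | step 11 | (2Z,6E)-4-[(2R)-butan-2-yl]-8-[(tert-butyldimethylsilyl)oxy]-5-ethenyl-5-methylocta-2,6-dienal | CC[C@@H](C)[C@@H](/C=C\C=O)[C@](C)(C=C)/C=C/CO[Si](C)(C)C(C)(C)C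
F4 | step 24 | 5β,6β-O-dibutylstannylene acetal of 30 | CC[C@@H](C)[C@H]1C=C[C@H]2[C@@H]3O[Sn](CCCC)(CCCC)O[C@@H]3C[C@@H](C)[C@@H]2[C@@]1(C)C(=O)CCO[Si](C)(C)C(C)(C)C
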